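**Plan**

- Numbering: C1 methyl-bearing fusion carbon, C2/C3 CH2, C4 isopropyl carbinol, C5 fusion CH, C6 acyloxy carbon, C7=C8 (CH3 on C8), C9/C10 CH2.
- Retrosynthetic cuts, in order: the C6–O acyl bond; then C6–C7 and C8–C9 of the seven-membered ring, with C6–C9 re-formed; then C4–C5 of the five-membered carbinol ring; last C1–C2.
- Enabling feature: C7 and C8 (with the C8 methyl) are a two-carbon unit lodged between C6 and C9. The seven-membered ring (C1, C5, C6, C7, C8, C9, C10) is therefore a cyclopentanone ring (C1, C5, C6, C9, C10) into which methyl but-2-ynoate has been inserted.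
- Forward order: C1–C2 by copper-catalysed asymmetric conjugate addition to 3-methylcyclopent-2-en-1-one; carbinol ring closed by a SmI2 aldol (C4–C5) to a cis-diquinane; seven-membered ring by enamine–alkynoate (2+2) addition and cyclobutene opening; then demethoxycarbonylation, C6 reduction and acylation.
- Stereochemistry: C1 from the chiral copper catalyst; C5 (cis fusion) and C4 (oxygen syn to the ring carbonyl) relayed from C1 in the samarium aldol; C6 by chelation-controlled hydride delivery to the convex face.

Key step: step 7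

Remark: 16 is written as the conjugated alkylidene β-keto ester; a β,γ-unsaturated or enol tautomer, if present, should converge on the same enone 17 in step 8.

**Route**

Step 1
Reactants: 1 5-bromo-2-methylpent-2-ene; 2 3-methylcyclopent-2-en-1-one
Product: 5 (S)-trimethyl{[3-methyl-3-(4-methylpent-3-en-1-yl)cyclopent-1-en-1-yl]oxy}silane, via Grignard reagent 3 (not isolated), via bromomagnesium enolate 4 (not isolated)
Conditions: Mg, Et2O, 23 °C; then Cu(OTf)2 (3 mol %), chiral imidazolinium salt (N-heterocyclic carbene precursor, 4 mol %; enantiomer for Si-face delivery at C3 of 2), 2, Et2O, −30 → 0 °C; then TMSCl, Et3N, DMPU, 0 → 23 °C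
Reagents that add atoms: chlorotrimethylsilane, C[Si](C)(C)Cl
Why: Copper-catalysed asymmetric conjugate addition of a Grignard reagent to a β-substituted cyclic enone under carbene–copper control should deliver the homoprenyl group to the Si face of C3 and so set the quaternary centre (the future C1), and O-silylation of the magnesium enolate fixes the enolate regiochemistry between the future C5 and C6.

Step 2
Reactants: 5
Product: 6 (3S)-2-bromo-3-methyl-3-(4-methylpent-3-en-1-yl)cyclopentan-1-one (both C2 epimers)
Conditions: NBS, THF, −78 → 0 °C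
Reagents that add atoms: N-bromosuccinimide, O=C1CCC(=O)N1Br
Why: α-Halogenation of a silyl enol ether places bromine only on ring C2 (the future C5), the isolated trisubstituted alkene being far less nucleophilic at low temperature, and the CHBr centre may form as a mixture because it is erased in step 5.

Step 3
Reactants: 6
Product: 7 (3S)-2-bromo-3-[2-(3,3-dimethyloxiran-2-yl)ethyl]-3-methylcyclopentan-1-one (diastereomer mixture)
Conditions: mCPBA, NaHCO3, CH2Cl2, 0 °C
Reagents that add atoms: meta-chloroperbenzoic acid, O=C(OO)c1cccc(Cl)c1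
Why: Prilezhaev epoxidation of the electron-rich trisubstituted alkene should be much faster than Baeyer–Villiger oxidation of the α-bromo ketone, and the uncontrolled oxirane stereocentre is destroyed in step 4.

Step 4
Reactants: 7
Product: 8 (3S)-2-bromo-3-methyl-3-(4-methyl-3-oxopentyl)cyclopentan-1-one (both C2 epimers)
Conditions: BF3·OEt2 (0.3 equiv), CH2Cl2, −78 → −20 °C
Reagents that add atoms: none
Why: Meinwald rearrangement, in which the Lewis acid opens the oxirane at its tertiary carbon and a 1,2-hydride shift from the adjacent CH gives the isopropyl ketone, while the α-bromo ketone is inert to BF3.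

Step 5
Reactants: 8
Product: 10 (3aS,6R,6aR)-6-hydroxy-3a-methyl-6-(propan-2-yl)hexahydropentalen-1(2H)-one, via samarium enolate 9 (not isolated)
Conditions: SmI2 (2.1 equiv), THF, −78 °C; then pH 7 buffer
Reagents that add atoms: none
Why: Two electrons from SmI2 cleave the C–Br bond to a trivalent-samarium enolate located only between C5 and C6, which closes the carbinol ring by a Reformatsky-type intramolecular aldol (5-exo-trig) onto the isopropyl ketone; the two-carbon tether from C1 enforces the cis fusion at C5, and the samarium-bridged transition state puts the C4 oxygen syn to the ring carbonyl and the isopropyl group on the convex face.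

Step 6
Reactants: 10
Product: 11 (3aS,6R,6aR)-3a-methyl-6-(propan-2-yl)-6-[(triethylsilyl)oxy]hexahydropentalen-1(2H)-one
Conditions: TESOTf, 2,6-lutidine, CH2Cl2, −78 → 0 °C
Reagents that add atoms: triethylsilyl trifluoromethanesulfonate, CC[Si](CC)(CC)OS(=O)(=O)C(F)(F)F
Why: Silyl triflate silylation reaches hindered tertiary alcohols, and capping the aldol oxygen blocks retro-aldol cleavage and amine-induced dehydration in step 7 without touching any stereocentre.

Step 7
Reactants: 11; 12 methyl but-2-ynoate
Product: 16 methyl (3R,3aR,8aR)-6,8a-dimethyl-4-oxo-3-(propan-2-yl)-3-[(triethylsilyl)oxy]-1,2,3,3a,4,7,8,8a-octahydroazulene-5-carboxylate, via pyrrolidine enamine 13 (not isolated), via aminocyclobutene 14 (not isolated), via ring-enlarged dienamine 15 (not isolated)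
Conditions: pyrrolidine (5 equiv), TsOH·H2O (5 mol %), PhMe, reflux, Dean–Stark; concentrate; 12 (3 equiv), PhMe, 110 °C, sealed tube; then AcOH–NaOAc–H2O, THF, 40 °C
Reagents that add atoms: water, O
Why: The less substituted enamine 13 (C6=C9) attacks through C9 the methyl-bearing alkyne carbon of 12, the resulting allenolate carbon C7 closes on the iminium carbon C6 to give aminocyclobutene 14, and the old C6–C9 bond then breaks in a nitrogen-pushed, ester-pulled ring opening to dienamine 15, a vinylogous carbamate that buffered aqueous acid hydrolyses to 16. The closest known reaction is the two-carbon ring enlargement of cyclic ketone enamines with acetylenic esters, applied here to a slower β-methyl alkynoate, hence the heating in an apolar aprotic solvent. The four-membered ring closes by 4-exo-trig attack of C7 on the C6=N+ bond; the seven-membered ring is not closed by bond formation but arises when the fused cyclobutene opens (a 4π electrocyclic opening in its polar, stepwise form), which inserts C7–C8 between C6 and C9. No stereocentre of 16 is made here: C6 and C9 of 14 are transient, and C1, C4 and C5 are spectators because a C5=C6 enamine would be tetrasubstituted and clash with the crowded C4. Two regiochemical demands must be met: enamine formation toward C9, secured by the ring-fusion and C4 substituents flanking C5, and bonding of C9 to the alkyne carbon β to the ester, secured by the ester polarisation. Ring closure rather than proton transfer within the zwitterion is favoured by the absence of protic additives.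

Step 8
Reactants: 16
Product: 17 (3R,3aR,8aR)-6,8a-dimethyl-3-(propan-2-yl)-3-[(triethylsilyl)oxy]-2,3,3a,7,8,8a-hexahydroazulen-4(1H)-one
Conditions: LiCl, H2O (2 equiv), DMSO, 140 °C
Reagents that add atoms: none
Why: Krapcho demethoxycarbonylation, in which chloride demethylates the ester, the β,γ-unsaturated tautomer of the keto carboxylate loses CO2 and the dienolate is reprotonated to the conjugated C7=C8 enone, under near-neutral conditions that the silyl ether should tolerate.

Step 9
Reactants: 17
Product: 18 (3R,3aR,8aR)-3-hydroxy-6,8a-dimethyl-3-(propan-2-yl)-2,3,3a,7,8,8a-hexahydroazulen-4(1H)-one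
Conditions: HF·pyridine, pyridine, THF, 0 → 23 °C
Reagents that add atoms: none
Why: Fluoride cleavage of the triethylsilyl ether under buffered, weakly acidic conditions frees the C4 hydroxyl without the retro-aldol opening that a basic fluoride source could trigger in this β-hydroxy ketone.

Step 10
Reactants: 18
Product: 19 (3R,3aS,4R,8aR)-6,8a-dimethyl-3-(propan-2-yl)-1,2,3,3a,4,7,8,8a-octahydroazulene-3,4-diol
Conditions: Et2BOMe, THF–MeOH (4:1), −78 °C, 1 h; NaBH4, −78 °C; then AcOH, MeOH co-evaporation
Reagents that add atoms: none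
Why: Narasaka–Prasad reduction, in which Et2BOMe ties the C4 hydroxyl and the C6 carbonyl into a six-membered boron chelate lying in the concave fold of the cis-fused bicycle, so that borohydride should attack C6 in 1,2 fashion from the open convex face (the side of H5) and set C6 with its oxygen syn to the C4 oxygen.

Step 11
Reactants: 20 isovanillic acid (3-hydroxy-4-methoxybenzoic acid)
Product: 22 3-[(tert-butyldimethylsilyl)oxy]-4-methoxybenzoic acid, via bis-silyl derivative 21 (not isolated)
Conditions: TBSCl (2.5 equiv), imidazole, DMF, 23 °C; then AcOH–H2O–THF, 23 °C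
Reagents that add atoms: tert-butyldimethylsilyl chloride, CC(C)(C)[Si](C)(C)Cl
Why: Exhaustive silylation followed by selective hydrolysis of the much more labile silyl ester leaves the aryl silyl ether and a free carboxylic acid.

Step 12
Reactants: 19; 22
Product: 23 (3R,3aS,4R,8aR)-3-hydroxy-6,8a-dimethyl-3-(propan-2-yl)-1,2,3,3a,4,7,8,8a-octahydroazulen-4-yl 3-[(tert-butyldimethylsilyl)oxy]-4-methoxybenzoate
Conditions: DCC, DMAP, CH2Cl2, 0 → 23 °C
Reagents that add atoms: none
Why: Steglich esterification should acylate only the secondary allylic C6 hydroxyl, the tertiary C4 hydroxyl being too hindered, and it forms the acyl–oxygen bond so that the C6 configuration is retained.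

Step 13
Reactants: 23
Product: 24 (3R,3aS,4R,8aR)-3-hydroxy-6,8a-dimethyl-3-(propan-2-yl)-1,2,3,3a,4,7,8,8a-octahydroazulen-4-yl 3-hydroxy-4-methoxybenzoate
Conditions: Bu4NF (1.1 equiv), AcOH (1.1 equiv), THF, 0 °C
Reagents that add atoms: none
Why: Fluoride desilylation cleaves the aryl silyl ether rapidly, and the acetic acid buffer should suppress phenoxide- or alkoxide-mediated acyl migration and ester cleavage.

**Compound list**

1 | 5-bromo-2-methylpent-2-ene | CC(C)=CCCBr | starting material
2 | 3-methylcyclopent-2-en-1-one | CC1=CC(=O)CC1 | starting material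
3 | (4-methylpent-3-en-1-yl)magnesium bromide | CC(C)=CCC[Mg]Br | intermediate
4 | bromomagnesium (S)-3-methyl-3-(4-methylpent-3-en-1-yl)cyclopent-1-en-1-olate | Br[Mg]OC1=C[C@@](C)(CCC=C(C)C)CC1 | intermediate
5 | (S)-trimethyl{[3-methyl-3-(4-methylpent-3-en-1-yl)cyclopent-1-en-1-yl]oxy}silane | C[Si](C)(C)OC1=C[C@@](C)(CCC=C(C)C)CC1 | intermediate
6 | (3S)-2-bromo-3-methyl-3-(4-methylpent-3-en-1-yl)cyclopentan-1-one, both C2 epimers | O=C1CC[C@](C)(CCC=C(C)C)C1Br | intermediate
7 | (3S)-2-bromo-3-[2-(3,3-dimethyloxiran-2-yl)ethyl]-3-methylcyclopentan-1-one, diastereomer mixture | O=C1CC[C@](C)(CCC2OC2(C)C)C1Br | intermediate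
8 | (3S)-2-bromo-3-methyl-3-(4-methyl-3-oxopentyl)cyclopentan-1-one, both C2 epimers | O=C1CC[C@](C)(CCC(=O)C(C)C)C1Br | intermediate
9 | diiodosamarium (R)-3-methyl-3-(4-methyl-3-oxopentyl)cyclopent-1-en-1-olate (trivalent samarium enolate, quaternary carbon unchanged from 8) | I[Sm](I)OC1=C[C@@](C)(CCC(=O)C(C)C)CC1 | intermediate
10 | (3aS,6R,6aR)-6-hydroxy-3a-methyl-6-(propan-2-yl)hexahydropentalen-1(2H)-one | O=C2CC[C@]3(C)CC[C@@](O)(C(C)C)[C@H]23 | intermediate
11 | (3aS,6R,6aR)-3a-methyl-6-(propan-2-yl)-6-[(triethylsilyl)oxy]hexahydropentalen-1(2H)-one | O=C2CC[C@]3(C)CC[C@@](O[Si](CC)(CC)CC)(C(C)C)[C@H]23 | intermediate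
12 | methyl but-2-ynoate | CC#CC(=O)OC | starting material
13 | 1-{6a-methyl-4-(propan-2-yl)-4-[(triethylsilyl)oxy]-1,3a,4,5,6,6a-hexahydropentalen-3-yl}pyrrolidine (C6=C9 enamine of 11, stereocentres as in 11) | C1CCN(C1)C2=CC[C@]3(C)CC[C@@](O[Si](CC)(CC)CC)(C(C)C)[C@H]23 | intermediate
14 | fused aminocyclobutene: four-membered ring C6–C7=C8–C9 annulated on the C6–C9 bond of 11, pyrrolidin-1-yl on C6, CO2CH3 on C7, CH3 on C8 (C1, C4, C5 as in 11; C6 and C9 unassigned) | COC(=O)C1=C(C)C2C[C@]3(C)CC[C@@](O[Si](CC)(CC)CC)(C(C)C)[C@@H]3C12N4CCCC4 | intermediate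
15 | methyl 6,8a-dimethyl-3-(propan-2-yl)-4-(pyrrolidin-1-yl)-3-[(triethylsilyl)oxy]-1,2,3,3a,8,8a-hexahydroazulene-5-carboxylate (stereocentres as in 11) | C1CCN(C1)C2=C(C(=O)OC)C(C)=CC[C@]3(C)CC[C@@](O[Si](CC)(CC)CC)(C(C)C)[C@H]23 | intermediate
16 | methyl (3R,3aR,8aR)-6,8a-dimethyl-4-oxo-3-(propan-2-yl)-3-[(triethylsilyl)oxy]-1,2,3,3a,4,7,8,8a-octahydroazulene-5-carboxylate | O=C2C(C(=O)OC)=C(C)CC[C@]3(C)CC[C@@](O[Si](CC)(CC)CC)(C(C)C)[C@H]23 | intermediate
17 | (3R,3aR,8aR)-6,8a-dimethyl-3-(propan-2-yl)-3-[(triethylsilyl)oxy]-2,3,3a,7,8,8a-hexahydroazulen-4(1H)-one | O=C2C=C(C)CC[C@]3(C)CC[C@@](O[Si](CC)(CC)CC)(C(C)C)[C@H]23 | intermediate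
18 | (3R,3aR,8aR)-3-hydroxy-6,8a-dimethyl-3-(propan-2-yl)-2,3,3a,7,8,8a-hexahydroazulen-4(1H)-one | O=C2C=C(C)CC[C@]3(C)CC[C@@](O)(C(C)C)[C@H]23 | intermediate
19 | (3R,3aS,4R,8aR)-6,8a-dimethyl-3-(propan-2-yl)-1,2,3,3a,4,7,8,8a-octahydroazulene-3,4-diol (numbered as the target) | O[C@@H]2C=C(C)CC[C@]3(C)CC[C@@](O)(C(C)C)[C@H]23 | intermediate
20 | 3-hydroxy-4-methoxybenzoic acid (isovanillic acid) | COc1ccc(C(=O)O)cc1O | starting material
21 | tert-butyldimethylsilyl 3-[(tert-butyldimethylsilyl)oxy]-4-methoxybenzoate | COc1ccc(C(=O)O[Si](C)(C)C(C)(C)C)cc1O[Si](C)(C)C(C)(C)C | intermediate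
22 | 3-[(tert-butyldimethylsilyl)oxy]-4-methoxybenzoic acid | COc1ccc(C(=O)O)cc1O[Si](C)(C)C(C)(C)C | intermediate
23 | (3R,3aS,4R,8aR)-3-hydroxy-6,8a-dimethyl-3-(propan-2-yl)-1,2,3,3a,4,7,8,8a-octahydroazulen-4-yl 3-[(tert-butyldimethylsilyl)oxy]-4-methoxybenzoate | COc1ccc(C(=O)O[C@@H]2C=C(C)CC[C@]3(C)CC[C@@](O)(C(C)C)[C@H]23)cc1O[Si](C)(C)C(C)(C)C | intermediate
24 | (3R,3aS,4R,8aR)-3-hydroxy-6,8a-dimethyl-3-(propan-2-yl)-1,2,3,3a,4,7,8,8a-octahydroazulen-4-yl 3-hydroxy-4-methoxybenzoate | COc1ccc(C(=O)O[C@@H]2C=C(C)CC[C@]3(C)CC[C@@](O)(C(C)C)[C@H]23)cc1O | target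

**Step count**

Total: 13 steps. Longest linear sequence: 12 steps (steps 1–10, 12, 13); step 11 is a one-step side branch.

**Steps most likely to fail**

Step 7 (ring enlargement). Enamine formation at the crowded ketone may stall. The β-methyl alkynoate may add so slowly that the enamine decomposes. The zwitterion may transfer a proton and end as the open-chain Michael adduct, or its pyranone, instead of closing the four-membered ring. Prolonged heating could also let the iminium tautomerise toward C5 and expel the silyloxy group. The fallback sets out from 11 and comes back at 17. Enamine 13 would be made as before and treated with methyl propiolate (PhMe, 23 → 60 °C), the acetylenic ester for which this ring enlargement is fast. This should give the aminocyclobutene lacking the C8 methyl F1, which opens to the des-methyl dienamine F2, and buffered hydrolysis should give the des-methyl keto ester F3. Krapcho demethoxycarbonylation (LiCl, wet DMSO, 140 °C) would give the C8-unsubstituted cycloheptenone F4. Conjugate addition of Me2CuLi with TMSCl (THF, −78 °C) would install the C8 methyl and trap the enolate as the 8-methyl enol trimethylsilyl ether F5. Saegusa–Ito oxidation with Pd(OAc)2 in MeCN would then restore the C7=C8 double bond and give 17; the C8 stereocentre made in the cuprate step is erased.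

Step 1 (asymmetric conjugate addition). Facial discrimination by the copper catalyst on the five-membered enone may be insufficient, or O-silylation of the magnesium enolate incomplete, so that enantiopurity or regiochemical purity is lost. The fallback sets out from Grignard reagent 3 and comes back at 5, with the roles of the two carbon substituents exchanged. Reagent 3 would add 1,2 to commercial 3-ethoxycyclopent-2-en-1-one to give the tertiary allylic alcohol adduct F6, which dilute HCl should transpose (Stork–Danheiser) to 3-(4-methylpent-3-en-1-yl)cyclopent-2-en-1-one F7. Me3Al with catalytic Cu(O2CC4H3S) (copper thiophene-2-carboxylate) and a chiral phosphoramidite in Et2O at −30 °C would add the methyl group to give the dimethylaluminium enolate F8, which TMSOTf would silylate in the same flask to 5. The ligand enantiomer would be chosen to give the same (S) configuration.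

Step 5 (samarium aldol). The samarium enolate may be protonated before it cyclises onto the hindered isopropyl ketone, the aldolate may revert on warming, or the isopropyl ketone may be reduced to its ketyl. The fallback sets out from 8 and comes back at 10. Zn dust with TMSCl and TMEDA in Et2O would convert the α-bromo ketone regiospecifically into the keto enol trimethylsilyl ether F9. TiCl4 in CH2Cl2 at −78 °C would then close the ring by an intramolecular Mukaiyama aldol, which is irreversible because silicon is transferred, and aqueous work-up should give 10. The tether again enforces the cis fusion and the isopropyl group should again prefer the convex face.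

**Further compounds**

F1 | step 7 | aminocyclobutene from 13 and methyl propiolate (as 14 without the C8 methyl) | COC(=O)C1=CC2C[C@]3(C)CC[C@@](O[Si](CC)(CC)CC)(C(C)C)[C@@H]3C12N4CCCC4
F2 | step 7 | methyl 8a-methyl-3-(propan-2-yl)-4-(pyrrolidin-1-yl)-3-[(triethylsilyl)oxy]-1,2,3,3a,8,8a-hexahydroazulene-5-carboxylate | C1CCN(C1)C2=C(C(=O)OC)C=CC[C@]3(C)CC[C@@](O[Si](CC)(CC)CC)(C(C)C)[C@H]23
F3 | step 7 | methyl 8a-methyl-4-oxo-3-(propan-2-yl)-3-[(triethylsilyl)oxy]-1,2,3,3a,4,7,8,8a-octahydroazulene-5-carboxylate | O=C2C(C(=O)OC)=CCC[C@]3(C)CC[C@@](O[Si](CC)(CC)CC)(C(C)C)[C@H]23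
F4 | step 7 | 8a-methyl-3-(propan-2-yl)-3-[(triethylsilyl)oxy]-2,3,3a,7,8,8a-hexahydroazulen-4(1H)-one | O=C2C=CCC[C@]3(C)CC[C@@](O[Si](CC)(CC)CC)(C(C)C)[C@H]23
F5 | step 7 | enol trimethylsilyl ether (C6=C7) of the 8-methyl ketone, C8 epimers | C[Si](C)(C)OC2=CC(C)CC[C@]3(C)CC[C@@](O[Si](CC)(CC)CC)(C(C)C)[C@H]23
F6 | step 1 | 3-ethoxy-1-(4-methylpent-3-en-1-yl)cyclopent-2-en-1-ol | CCOC1=CC(O)(CCC=C(C)C)CC1
F7 | step 1 | 3-(4-methylpent-3-en-1-yl)cyclopent-2-en-1-one | O=C1C=C(CCC=C(C)C)CC1
F8 | step 1 | dimethylaluminium (S)-3-methyl-3-(4-methylpent-3-en-1-yl)cyclopent-1-en-1-olate | C[Al](C)OC1=C[C@@](C)(CCC=C(C)C)CC1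
F9 | step 5 | 2-methyl-5-{1-methyl-3-[(trimethylsilyl)oxy]cyclopent-2-en-1-yl}pentan-3-one (quaternary carbon as in 8) | C[Si](C)(C)OC1=C[C@@](C)(CCC(=O)C(C)C)CC1
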